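The slow part of this chemistry comes after G has fallen away: in the violet run G reads 2.5% at 10.0 s, yet X stands at 25.6% at 30.0 s and is still climbing at 54.4% at 120 s. On the list of suspects, X comes from L + Q → X, so the question for each new flask is how long L survives beside Q.

in all of them: G 0.037 M; D 0.0351 M
- green: J 0.051 M; run made earlier
- blue: J 0.16 M; run made earlier
- violet: J 0.38 M; run made earlier
- north-west: J 0.0670 M; time 4.0 min
- south-east: J 0.170 M; time 4.0 min
- north: J 0.420 M; time 4.0 min

| run | time / s | X / % | G / % |
|---|---|---|---|
| green | 10.0 | 0.8 | 64.9 |
| green | 30.0 | 4.0 | 34.0 |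
| green | 60.0 | 7.9 | 20.3 |
| green | 80.0 | 9.6 | 16.2 |
| green | 120 | 11.6 | 12.1 |
| blue | 10.0 | 3.7 | 22.7 |
| blue | 30.0 | 15.6 | 1.6 |
| blue | 60.0 | 30.1 | 0.9 |
| blue | 80.0 | 35.2 | 0.1 |
| blue | 120 | 43.4 | 0.2 |
| violet | 10.0 | 7.5 | 2.5 |
| violet | 30.0 | 25.6 | 0 |
| violet | 60.0 | 38.9 | 0 |
| violet | 80.0 | 46.0 | 1.2 |
| violet | 120 | 54.4 | 0 |

(scatter of a reading: 0.5 percentage points)

- in percentages every species weighs as the G in it: one Z counts as two
- the numbers in the tables scatter by 0.5 percentage points (one standard deviation)
- on the list of suspects stand: G + L -> Z; G + J -> L; J + D -> Q; L + Q -> X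

* which of the two there is more of at the end, counted by the G in each, north-west (Z / X)
* which of the two there is more of at the end, counted by the G in each, south-east (Z / X)
* which of the two there is more of at the end, counted by the G in each, north (Z / X)
* how much X is there at the end, in percent of the G charged: north-west
* how much X is there at the end, in percent of the G charged: south-east
* how much X is there at the end, in percent of the G charged: north

The rate of that step is k[L][Q]. While [Q] is held at a given value, L decays in pseudo-first-order fashion, and the clearing time, 1/(k[Q]), is the time in which L falls to about a third of its amount.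

My own reckoning reads k from violet between 10.0 s and 30.0 s, replacing the curve by its mean. X rises at 0.0201 M min⁻¹ around a mean X of 0.00612 M. Taking [Q] as D charged less X gives 0.0290 M, and taking [L] as G charged less X gives 0.0309 M, so k reads 0.374 M⁻¹ s⁻¹. Averaging the two end products of [L][Q] instead shifts that product by 1.25%, so the mean costs little. The larger doubt is Z: any G that went to Z makes [L] smaller than counted, so this k is a low reading.

The forecast names Z as the larger in north-west, X in south-east and X in north. It puts X at 29% (21% to 37%), 55% (49% to 62%) and 69% (63% to 76%), on the ground that “G + L → Z wins when little J is left over after D”. For south-east my own reckoning starts from the last blue reading, where J was charged at 0.16 M against 0.170 M. Taking [Q] as D charged less X, blue holds 0.0190 M there, so my clearing time is 2.34 min, longer than the 2.00 min between that reading's time and the time asked. So I expect south-east still to be making X when read.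

North-west, south-east and north, in that order, give X of 26.5%, 54.9% and 68.0% beside Z of 70.5%, 37.6% and 18.1%, so the larger species are Z, X and X, as forecast.

    G + L → Z (k = 2.30 M⁻¹ s⁻¹)
    G + J → L (k = 0.950 M⁻¹ s⁻¹)
    J + D → Q (k = 1.70 M⁻¹ s⁻¹)
    L + Q → X (k = 0.450 M⁻¹ s⁻¹)

South-east has not come to rest at 4.00 min: it holds [Q] = 0.0148 M and L at 7.47%, and the clearing time from the violet reading is 3.01 min. By 40.0 min, X has risen from 54.9% to 62.4% and L reads 0%, while Z stays at 37.6%. The same flask charged with 0.021 M of D holds [Q] = 0.00550 M at 4.00 min, which gives a clearing time of 8.10 min, and there L stands at 21.6% beside X at 41.9%.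

Readings and results stem from a simulated flask on assumed constants, noise included.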